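Per mole of partner charged, the west run holds 0.488 mole of product at 110 min, with 0.122 M of starting material unreacted by subtraction and 0.0819 M of partner not in product. The question for the north-west run is whether its charge and its 110 min can stay.

all flasks: catalyst 0.00200 M
- west: starting material 0.200 M; partner 0.160 M
- east: starting material 0.100 M; partner 0.0600 M
- north-east: starting material 0.200 M; partner 0.240 M
- north-west: starting material 0.600 M; partner 0.320 M; time 110 min

| west run: time / min | west run: [product] / M | east run: time / min | east run: [product] / M | north-east run: time / min | north-east run: [product] / M |
|---|---|---|---|---|---|
| 14 | 0.0316 | 14 | 0.0110 | 14 | 0.0437 |
| 28 | 0.0452 | 28 | 0.0156 | 28 | 0.0662 |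
| 41 | 0.0606 | 41 | 0.0143 | 41 | 0.0804 |
| 55 | 0.0683 | 55 | 0.0155 | 55 | 0.0912 |
| 69 | 0.0657 | 69 | 0.0186 | 69 | 0.0927 |
| 82 | 0.0746 | 82 | 0.0213 | 82 | 0.1003 |
| 96 | 0.0734 | 96 | 0.0241 | 96 | 0.1005 |
| 110 | 0.0781 | 110 | 0.0197 | 110 | 0.1059 |

(readings scatter by 0.002 M)

- the exponent of [starting material] in the starting rate at the charge of the west run (at the point where two percent of the starting material have become product) (one fixed amount of product, the same in the runs compared)
- the exponent of [partner] in the starting rate at the charge of the west run (at the point where two percent of the starting material have become product)
- product in the north-west run at 110 min, as a share of the starting material charged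

- Overall: starting material + partner -> product, with catalyst as catalyst.
- Constant volume, constant temperature.
- Bound and free are read together.
- "The second partner" is partner.
- An order is taken over about fifteen percent of the charge, up and down.

My reckoning follows one partner molecule to a fork: it becomes product or it is lost. This is a choice, since no reading shows the partner directly.

fork odds = c(product) / (c(partner, charged) − c(product)); west run: 0.954

These fork odds, product made per partner not in product, are the quantity to carry forward; partner still unreacted at the last reading counts here as lost.

A loss on its own clock should show in the approach to the plateau. By 14 min the west run has reached 0.405 of its last reading and the north-east run 0.413, although its partner charge is 1.50 times larger. Taking the last reading as the plateau, the west figure gives a rough first-order clock of 0.0370 min⁻¹. On that clock of the west run, borrowed for the north-west run, hardly any of the approach remains at 110 min, so the time stays.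

The charge depends on how the odds scale. The first readings, compared at equal time and not at equal product, give rough exponents, though the east reading carries 18.2% scatter:

exponent of c(partner), north-east against west: 0.800

exponent of c(starting material), west against east: 0.391

With the loss per partner molecule taken as independent of the charge, the odds go with the rate per partner molecule:

north-west odds = west odds × 1.54 × 0.870 = 1.28

In this reckoning the extra starting material of the north-west run raises the odds more than its extra partner lowers them. Partner is the limiting reagent in the north-west run, and a share 0.560 of it gives 0.179 M of product, or 29.9% of the starting material. The charge stays.

The forecast, holding that “this looks like an equilibrium”, gives exponents of 0.6 and 0.87 and a yield of 38.8% (range 36.5% to 40.5%), higher than my 29.9%.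

The north-west run gives 33.2% of the starting material at 110 min, which is 0.199 M of product from 0.320 M of partner, so its fork odds are 1.65. The exponents at the west charge are 0.64 and 0.87, and in the same rule they give odds of 1.76.

    catalyst + partner ⇌ catalyst-reagent complex, settled at all times (1.320 L mol⁻¹)
    catalyst-reagent complex + starting material → product + catalyst (104.4 L mol⁻¹ min⁻¹)
    partner → lost reagent (0.01668 min⁻¹)
    2 starting material ⇌ idle substrate dimer, settled at all times (12.40 L mol⁻¹)

The loss at the fork is the step from partner to lost reagent, with a mean life of 60.0 min. For the north-east run the rule gives odds of 0.906, hence 0.114 M of product, and its reading at 110 min is 0.1059 M.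

The runs stem from a simulated flask for substances that don't exist.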